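**Plan**
- Retrosynthesis: the C15 acetate and C19 ester are adjusted last, then C9–C11 is cut (C9 enol triflate plus C11–C16 alkylborane). Ring A is then opened at C1–C10 and C2–C3 together with C4–C18, which removes an ethylene unit and a methyl group and leaves a cyclohexenone that carries an acrylate.
- Enabling feature: C10 is α to C9 (a ketone until the C8=C9 alkene is made) and C3 is β to the C19 carboxyl carbon on C4. A C10 enolate and a C4 acrylate can therefore be bridged by a two-carbon unit that is electrophilic at C1 and then nucleophilic at C2 (phenyl vinyl sulfone).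
- Mapping: (R)-carvone is ring B (C5–C10) with C17 and the C5 stereocentre; its isopropenyl group is C4, C3 and C19.
- Forward: methylate (C20), oxidise the isopropenyl methyl to an acrylate ester, close ring A in one pot (Michael, Michael, methylation), convert the enone into the C9 enol triflate, couple the side chain, remove sulfone and silyl groups, acetylate.
- Stereochemistry: C5 is bought with carvone; C10 and C4 are relayed from it in the ring-closing step; 13E is bought with the enynol.

Key step: step 6

Remark: labdane numbering is used in the text. Compounds 3–7 are epimer mixtures at the methyl-bearing carbon next to the ketone (the later C10, erased in step 6). Compounds 12, 14 and 19 are undefined at the sulfone-bearing C2 (removed in step 11). The SMILES leave these two centres open. Compounds 1, 8 and 15 are taken as commercial.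

**Step 1**
Reactants: 1 (R)-carvone
Product: 3 (5R)-2,6-dimethyl-5-(prop-1-en-2-yl)cyclohex-2-en-1-one (6-methylcarvone; C6 epimers), via lithium dienolate of carvone 2 (not isolated)
Conditions: LDA, THF, −78 °C; MeI, −78 → 0 °C
Reagents that add atoms: iodomethane, CI
Why: Kinetic α′-deprotonation gives the cross-conjugated lithium dienolate, which is C-methylated (enolate alkylation), mainly trans to the isopropenyl group; the epimer composition does not matter because step 6 planarises this carbon again.

**Step 2**
Reactants: 3 6-methylcarvone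
Product: 4 (5R)-5-(3-chloroprop-1-en-2-yl)-2,6-dimethylcyclohex-2-en-1-one
Conditions: Ca(OCl)2, solid CO2, CH2Cl2/H2O, 0 °C
Reagents that add atoms: calcium hypochlorite, [Ca+2].[O-]Cl.[O-]Cl
Why: Ene-type allylic chlorination by HOCl should attack only the electron-rich 1,1-disubstituted alkene, with shift of the double bond, and leave the conjugated enone untouched.

**Step 3**
Reactants: 4 allylic chloride
Product: 5 2-[(1R)-2,4-dimethyl-3-oxocyclohex-4-en-1-yl]prop-2-enal
Conditions: N-methylmorpholine N-oxide, NaI (cat.), MeCN, rt → 40 °C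
Reagents that add atoms: N-methylmorpholine N-oxide, C[N+]1([O-])CCOCC1
Why: Kornblum-type oxidation, in which the N-oxide oxygen displaces the iodide-activated allylic chloride and loss of N-methylmorpholine then delivers the 2-substituted acrolein.

**Step 4**
Reactants: 5 enal
Product: 6 2-[(1R)-2,4-dimethyl-3-oxocyclohex-4-en-1-yl]prop-2-enoic acid
Conditions: NaClO2, NaH2PO4, 2-methyl-2-butene, t-BuOH/H2O, 0 °C → rt
Reagents that add atoms: sodium chlorite, [Na+].[O-]Cl=O
Why: Pinnick oxidation converts the conjugated aldehyde into the acrylic acid, and the alkene scavenger removes HOCl so that neither C=C bond of the substrate is chlorinated.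

**Step 5**
Reactants: 6 acrylic acid
Product: 7 2-(trimethylsilyl)ethyl 2-[(1R)-2,4-dimethyl-3-oxocyclohex-4-en-1-yl]prop-2-enoate
Conditions: Me3SiCH2CH2OH, DCC, DMAP (cat.), CH2Cl2, 0 °C → rt
Reagents that add atoms: 2-(trimethylsilyl)ethanol, C[Si](C)(C)CCO
Why: Steglich esterification under neutral conditions; this ester is chosen because fluoride can later free the hindered axial C19 acid by attack at silicon instead of at the carbonyl group.

**Step 6**
Reactants: 7 keto acrylate; 8 phenyl vinyl sulfone
Product: 12 2-(trimethylsilyl)ethyl (4S,5R,10S)-9-oxo-2-(phenylsulfonyl)-11,12,13,14,15,16-hexanorlabd-7-en-19-oate, via lithium dienolate of the keto acrylate 9 (not isolated), via lithiated sulfone Michael adduct 10 (not isolated), via bicyclic lithium ester enolate 11 (not isolated)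
Conditions: LiN(SiMe3)2, THF, −78 °C; 8 (1.0 equiv), −78 → −20 °C; MeI, DMPU, −78 → 0 °C
Reagents that add atoms: iodomethane, CI
Why: LiN(SiMe3)2 removes the C10–H next to the C9 ketone to give the cross-conjugated dienolate 9, which adds through C10 to the CH2 of phenyl vinyl sulfone (C10–C1); the α-sulfonyl carbanion 10 then adds to the CH2 terminus of the acrylate held on C5 (C2–C3), and the ester enolate 11 so formed is C-methylated (C4–C18). The closest known reaction type is the Michael–Michael ring closure of a ketone enolate with two acceptors that ends in an enolate alkylation, a stepwise anionic [4+2] annulation. Ring A closes by 6-endo-trig conjugate addition through a chair in which the C1–C2 arm on C10 and the acrylate on C5 are both equatorial, so the decalin should be trans-fused. C10 is set by the carvone-derived C5 centre, because the acrylate group lies pseudoaxial beside the C10 methyl of the flat enolate and the sulfone enters from the other face (C1 trans to C4, methyl β and axial); C4 is set by that axial C10 methyl, which shields the β face of the exocyclic enolate so that MeI enters equatorially (α) and the ester is left axial (β, C19); C2 is not controlled and loses its substituent in step 11. The step needs carbanion 10 to choose the acrylate CH2 over C7 of the ring enone (which would give a bridged bicyclo[2.2.2]octanone) and over the ester carbonyl: the acrylate terminus is unsubstituted and is reached through the all-equatorial chair, whereas C7 sits next to the deactivating C8 methyl and is reached only through a boat with both arms axial; one equivalent of 8 is used so that neither 10 nor 11 meets a second acceptor.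

**Step 7**
Reactants: 12 bicyclic enone
Product: 14 2-(trimethylsilyl)ethyl (4S,5R,10S)-2-(phenylsulfonyl)-9-(trifluoromethylsulfonyloxy)-11,12,13,14,15,16-hexanorlabd-8-en-19-oate, via lithium C8=C9 enolate 13 (not isolated)
Conditions: LiBH(s-Bu)3, THF, −78 °C; PhNTf2, −78 °C → rt
Reagents that add atoms: N-phenylbis(trifluoromethanesulfonimide), O=S(=O)(N(c1ccccc1)S(=O)(=O)C(F)(F)F)C(F)(F)F
Why: Conjugate reduction delivers hydride to C7 (the C9 carbonyl is shielded by quaternary C10) and gives the C8=C9 enolate regiospecifically, which is O-sulfonylated to the tetrasubstituted enol triflate.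

**Step 8**
Reactants: 15 (2E)-3-methylpent-2-en-4-yn-1-ol
Product: 16 tert-butyldimethyl{[(2E)-3-methylpent-2-en-4-yn-1-yl]oxy}silane
Conditions: TBSCl, imidazole, DMF, 0 °C → rt
Reagents that add atoms: tert-butyldimethylsilyl chloride, CC(C)(C)[Si](C)(C)Cl
Why: Standard silylation of a primary allylic alcohol, giving an ether that tolerates borane, palladium and sodium amalgam.

**Step 9**
Reactants: 16 enyne silyl ether
Product: 17 tert-butyldimethyl{[(2E)-3-methylpenta-2,4-dien-1-yl]oxy}silane
Conditions: H2 (1 atm), Pd/CaCO3 poisoned with Pb(OAc)2, quinoline, hexane, rt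
Reagents that add atoms: none
Why: Lindlar semihydrogenation of the terminal alkyne should stop at the vinyl group and leave the (E)-trisubstituted alkene unchanged.

**Step 10**
Reactants: 17 diene silyl ether; 14 enol triflate
Product: 19 2-(trimethylsilyl)ethyl (4S,5R,10S,13E)-15-[(tert-butyldimethylsilyl)oxy]-2-(phenylsulfonyl)labda-8,13-dien-19-oate, via B-alkyl-9-BBN adduct 18 (not isolated)
Conditions: 9-BBN, THF, 0 °C → rt; then 14, PdCl2(dppf), AsPh3, Cs2CO3, DMF/THF/H2O, rt → 50 °C
Reagents that add atoms: 9-borabicyclo[3.3.1]nonane (9-BBN), B1C2CCCC1CCC2 (its boron stays only in 18)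
Why: 9-BBN hydroborates the monosubstituted terminus of the diene in anti-Markovnikov fashion, and the alkylborane then undergoes B-alkyl Suzuki–Miyaura coupling with the enol triflate to form C9–C11 with both alkene geometries retained.

**Step 11**
Reactants: 19 sulfone
Product: 20 2-(trimethylsilyl)ethyl (4S,5R,10S,13E)-15-[(tert-butyldimethylsilyl)oxy]labda-8,13-dien-19-oate
Conditions: Na(Hg), Na2HPO4, MeOH/THF, −20 °C → rt
Reagents that add atoms: none
Why: Reductive desulfonylation by electron transfer cleaves the C2–S bond and buffered methanol protonates the carbanion, while the hindered ester, the silyl ether and the unconjugated alkenes should be inert.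

**Step 12**
Reactants: 20 bis-silyl compound
Product: 21 (4S,5R,10S,13E)-15-hydroxylabda-8,13-dien-19-oic acid
Conditions: Bu4NF, THF, rt → 45 °C; aq. NH4Cl
Reagents that add atoms: none
Why: Fluoride cleaves the silyl ether and fragments the 2-(trimethylsilyl)ethyl ester by attack at silicon (loss of ethene), so the neopentyl axial ester needs no saponification.

**Step 13**
Reactants: 21 hydroxy acid
Product: 22 (4S,5R,10S,13E)-15-acetoxylabda-8,13-dien-19-oic acid
Conditions: Ac2O (1.2 equiv), pyridine, DMAP (cat.), CH2Cl2, 0 °C; aq. NaHCO3, then dilute citric acid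
Reagents that add atoms: acetic anhydride, CC(=O)OC(C)=O
Why: Acetylation of the unhindered primary allylic alcohol; the tertiary axial carboxylic acid should not be esterified and is recovered as the free acid after aqueous work-up.

**Compound list**
1 | (R)-carvone, (5R)-2-methyl-5-(prop-1-en-2-yl)cyclohex-2-en-1-one | CC1=CC[C@H](CC1=O)C(C)=C | starting material
2 | kinetic lithium dienolate of carvone | CC1=CC[C@H](C=C1O[Li])C(C)=C | intermediate
3 | (5R)-2,6-dimethyl-5-(prop-1-en-2-yl)cyclohex-2-en-1-one (C6 epimers, mainly trans) | CC1=CC[C@H](C(C)C1=O)C(C)=C | intermediate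
4 | (5R)-5-(3-chloroprop-1-en-2-yl)-2,6-dimethylcyclohex-2-en-1-one (C6 epimers) | CC1=CC[C@H](C(C)C1=O)C(=C)CCl | intermediate
5 | 2-[(1R)-2,4-dimethyl-3-oxocyclohex-4-en-1-yl]prop-2-enal (C2 epimers of the ring) | CC1=CC[C@H](C(C)C1=O)C(=C)C=O | intermediate
6 | 2-[(1R)-2,4-dimethyl-3-oxocyclohex-4-en-1-yl]prop-2-enoic acid (C2 epimers of the ring) | CC1=CC[C@H](C(C)C1=O)C(=C)C(=O)O | intermediate
7 | 2-(trimethylsilyl)ethyl 2-[(1R)-2,4-dimethyl-3-oxocyclohex-4-en-1-yl]prop-2-enoate (C2 epimers of the ring) | CC1=CC[C@H](C(C)C1=O)C(=C)C(=O)OCC[Si](C)(C)C | intermediate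
8 | phenyl vinyl sulfone | C=CS(=O)(=O)c1ccccc1 | starting material
9 | cross-conjugated lithium dienolate of 7 (C9–O–Li, C10=C9, C8=C7) | CC1=CC[C@H](C(C)=C1O[Li])C(=C)C(=O)OCC[Si](C)(C)C | intermediate
10 | lithiated sulfone after the first Michael addition: C10 carries methyl and CH2CH(Li)SO2Ph, the arm trans to the acrylate on C5 | CC1=CC[C@H]([C@](C)(CC([Li])S(=O)(=O)c2ccccc2)C1=O)C(=C)C(=O)OCC[Si](C)(C)C | intermediate
11 | bicyclic lithium ester enolate at C4 (trans-decalin, 5α-H, 10β-methyl, enone in ring B) | O=C1C(C)=CC[C@H]2C(=C(O[Li])OCC[Si](C)(C)C)CC(S(=O)(=O)c3ccccc3)C[C@]12C | intermediate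
12 | 2-(trimethylsilyl)ethyl (4S,5R,10S)-9-oxo-2-(phenylsulfonyl)-11,12,13,14,15,16-hexanorlabd-7-en-19-oate (4α-methyl, 4β-ester, 5α-H, 10β-methyl) | O=C1C(C)=CC[C@H]2[C@@](C)(C(=O)OCC[Si](C)(C)C)CC(S(=O)(=O)c3ccccc3)C[C@]12C | intermediate
13 | lithium C8=C9 enolate from conjugate reduction of 12 | [Li]OC1=C(C)CC[C@H]2[C@@](C)(C(=O)OCC[Si](C)(C)C)CC(S(=O)(=O)c3ccccc3)C[C@]12C | intermediate
14 | 2-(trimethylsilyl)ethyl (4S,5R,10S)-2-(phenylsulfonyl)-9-(trifluoromethylsulfonyloxy)-11,12,13,14,15,16-hexanorlabd-8-en-19-oate | O=S(=O)(OC1=C(C)CC[C@H]2[C@@](C)(C(=O)OCC[Si](C)(C)C)CC(S(=O)(=O)c3ccccc3)C[C@]12C)C(F)(F)F | intermediate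
15 | (2E)-3-methylpent-2-en-4-yn-1-ol | OC/C=C(\C)C#C | starting material
16 | tert-butyldimethyl{[(2E)-3-methylpent-2-en-4-yn-1-yl]oxy}silane | CC(C)(C)[Si](C)(C)OC/C=C(\C)C#C | intermediate
17 | tert-butyldimethyl{[(2E)-3-methylpenta-2,4-dien-1-yl]oxy}silane | CC(C)(C)[Si](C)(C)OC/C=C(\C)C=C | intermediate
18 | 9-[(3E)-5-(tert-butyldimethylsilyloxy)-3-methylpent-3-en-1-yl]-9-borabicyclo[3.3.1]nonane | CC(C)(C)[Si](C)(C)OC/C=C(\C)CCB1C2CCCC1CCC2 | intermediate
19 | 2-(trimethylsilyl)ethyl (4S,5R,10S,13E)-15-[(tert-butyldimethylsilyl)oxy]-2-(phenylsulfonyl)labda-8,13-dien-19-oate | CC(C)(C)[Si](C)(C)OC/C=C(\C)CCC1=C(C)CC[C@H]2[C@@](C)(C(=O)OCC[Si](C)(C)C)CC(S(=O)(=O)c3ccccc3)C[C@]12C | intermediate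
20 | 2-(trimethylsilyl)ethyl (4S,5R,10S,13E)-15-[(tert-butyldimethylsilyl)oxy]labda-8,13-dien-19-oate | CC(C)(C)[Si](C)(C)OC/C=C(\C)CCC1=C(C)CC[C@H]2[C@@](C)(C(=O)OCC[Si](C)(C)C)CCC[C@]12C | intermediate
21 | (4S,5R,10S,13E)-15-hydroxylabda-8,13-dien-19-oic acid | OC/C=C(\C)CCC1=C(C)CC[C@H]2[C@@](C)(C(=O)O)CCC[C@]12C | intermediate
22 | (4S,5R,10S,13E)-15-acetoxylabda-8,13-dien-19-oic acid | CC(=O)OC/C=C(\C)CCC1=C(C)CC[C@H]2[C@@](C)(C(=O)O)CCC[C@]12C | target

**Totals**
Total step count: 13. Longest linear sequence: 11 steps (steps 1–7 and 10–13); the side-chain branch (steps 8 and 9) joins at step 10.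

**Steps most likely to fail**

1. Step 6. The α-sulfonyl carbanion may close onto C7 of the ring enone (bridged bicyclic ketone) or be quenched by proton transfer before ring A forms, and the final enolate may be protonated instead of methylated.
Fallback (from 7, back at 12): the ring enone is masked so that no second acceptor exists in ring B. Nucleophilic epoxidation of 7 (H2O2, NaOH, MeOH, 0 °C), which should be faster at the enone than at the α-alkyl acrylate and anti to the C5 substituent, gives the 7,8-epoxy ketone 2-(trimethylsilyl)ethyl 2-[(1R)-4,5-epoxy-2,4-dimethyl-3-oxocyclohexyl]prop-2-enoate F1. In F1 only C10 can enolise. The same sequence (LiN(SiMe3)2; 8; MeI) gives the 7α,8α-epoxy analogue of 12 F2. SmI2 (THF/MeOH, −78 °C) opens the epoxy ketone at C8–O to the 7α-hydroxy-9-ketone F3. Mesylation and elimination (MsCl, Et3N; DBU) return enone 12.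

2. Step 10. Oxidative addition and transmetallation at the tetrasubstituted C9 triflate flanked by quaternary C10 may be slow, so that triflate hydrolysis and loss of the alkylborane by protodeboronation or β-hydride elimination take over.
Fallback (from 12 and 18, back at 19): the C9–C11 bond is made by carbonyl addition before the oxygen is removed. Iodination of 18 (I2, NaOMe) gives tert-butyl{[(2E)-5-iodo-3-methylpent-2-en-1-yl]oxy}dimethylsilane F4. Lithium–iodine exchange (t-BuLi, −78 °C), transmetallation with CeCl3 and 1,2-addition to enone 12 give the tertiary allylic alcohol 2-(trimethylsilyl)ethyl (13E)-15-[(tert-butyldimethylsilyl)oxy]-9-hydroxy-2-(phenylsulfonyl)labda-7,13-dien-19-oate F5. Ionic reduction (Et3SiH, BF3·OEt2, CH2Cl2, −78 °C) should ionise F5 to the C7–C8–C9 allyl cation and deliver hydride to the less hindered C7, giving 19.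

3. Step 3. Displacement of the allylic chloride by the N-oxide may be sluggish, and the reactive 2-substituted acrolein may be lost by conjugate addition of amine or by polymerisation.
Fallback (from 4, back at 5): substitution with KOAc (DMF, 60 °C) gives the allylic acetate 2-[(1R)-2,4-dimethyl-3-oxocyclohex-4-en-1-yl]prop-2-en-1-yl acetate F6. Methanolysis (K2CO3, MeOH) gives the allylic alcohol (5R)-5-(3-hydroxyprop-1-en-2-yl)-2,6-dimethylcyclohex-2-en-1-one F7. Oxidation with MnO2 (CH2Cl2) gives enal 5.

**Further compounds**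
F1 | step 6 | 2-(trimethylsilyl)ethyl 2-[(1R)-4,5-epoxy-2,4-dimethyl-3-oxocyclohexyl]prop-2-enoate (epoxide anti to the acrylate arm; C2 epimers of the ring) | C[C@@]12O[C@@H]1C[C@H](C(C)C2=O)C(=C)C(=O)OCC[Si](C)(C)C
F2 | step 6 | 2-(trimethylsilyl)ethyl (4S,5R,10S)-7α,8α-epoxy-9-oxo-2-(phenylsulfonyl)-11,12,13,14,15,16-hexanorlabdan-19-oate | O=C1[C@]2(C)O[C@@H]2C[C@H]3[C@@](C)(C(=O)OCC[Si](C)(C)C)CC(S(=O)(=O)c4ccccc4)C[C@]13C
F3 | step 6 | 2-(trimethylsilyl)ethyl (4S,5R,10S)-7α-hydroxy-9-oxo-2-(phenylsulfonyl)-11,12,13,14,15,16-hexanorlabdan-19-oate (C8 epimers) | O=C1C(C)[C@H](O)C[C@H]2[C@@](C)(C(=O)OCC[Si](C)(C)C)CC(S(=O)(=O)c3ccccc3)C[C@]12C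
F4 | step 10 | tert-butyl{[(2E)-5-iodo-3-methylpent-2-en-1-yl]oxy}dimethylsilane | CC(C)(C)[Si](C)(C)OC/C=C(\C)CCI
F5 | step 10 | 2-(trimethylsilyl)ethyl (4S,5R,10S,13E)-15-[(tert-butyldimethylsilyl)oxy]-9-hydroxy-2-(phenylsulfonyl)labda-7,13-dien-19-oate (C9 configuration open) | CC(C)(C)[Si](C)(C)OC/C=C(\C)CCC1(O)C(C)=CC[C@H]2[C@@](C)(C(=O)OCC[Si](C)(C)C)CC(S(=O)(=O)c3ccccc3)C[C@]12C
F6 | step 3 | 2-[(1R)-2,4-dimethyl-3-oxocyclohex-4-en-1-yl]prop-2-en-1-yl acetate | CC1=CC[C@H](C(C)C1=O)C(=C)COC(C)=O
F7 | step 3 | (5R)-5-(3-hydroxyprop-1-en-2-yl)-2,6-dimethylcyclohex-2-en-1-one | CC1=CC[C@H](C(C)C1=O)C(=C)CO
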